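**Plan**

- Cuts: the C4–OH of the lower unit (late benzylic C–H oxidation); the two interflavan bonds C4(M)–C8(L) and C4(U)–C8(M) (C8 aryllithium + flavan-4-one, then hydride); and, in every flavan unit, O1–C8a together with C3–C4.
- Enabling feature: each ring C is a pyran fused to the phloroglucinol-type ring A across C4a–C8a, so O1–C2=C3 is the enolate of a 4-oxygenated acetophenone, and C4 and C8a are the benzylic and aryl carbons of an ortho-bromobenzyl bromide. One C-benzylation/O-arylation domino joins them to an achiral flav-2-ene that serves all three units.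
- Forward: ring A synthon (steps 1–3) → flav-2-ene (step 4) → racemic flavan-3-one → both cis-flavan-3-ols → U ketone plus M and L bromides → U–M → C4 ketone of M → U–M–L → C4 hydroxylation of L → deprotection.
- Stereochemistry: C2/C3 of each unit by catalyst-controlled hydrogenation with dynamic kinetic resolution (cis). C4 of U and M by aryl addition, then hydride delivery anti to the axial 3-OTBS (3,4-cis). C4 of L by DDQ/H2O anti to 3-OTBS (3,4-trans).

Key step: step 4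

Remark: U, M and L are the upper, middle and lower flavan units. β is the face of ring C that carries the 2-aryl group in U and L (2S series), α the opposite face. The target is U (2β-aryl, 3β-OH, 4β-link), M (2α-aryl, 3α-OH, 4α-link), L (2β-aryl, 3β-OH, 4α-OH), i.e. (2S,3S,4R)/(2R,3R,4S)/(2S,3S,4R). Compound 1 is taken as commercially available. TBS = tert-butyldimethylsilyl.

**Route**

Step 1
Reactants: 1 1,3-bis(benzyloxy)-5-bromobenzene
Product: 2 2,4-bis(benzyloxy)-6-bromobenzaldehyde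
Conditions: POCl3, DMF, 0 → 80 °C; aq. NaOAc
Reagents that add atoms: N,N-dimethylformamide, CN(C)C=O; water, O
Why: Vilsmeier–Haack formylation should go para to one benzyloxy group and ortho to bromine (the site between the two benzyloxy groups is more hindered), as for 1-bromo-3,5-dimethoxybenzene; no stereocentre is formed.

Step 2
Reactants: 2 2,4-bis(benzyloxy)-6-bromobenzaldehyde
Product: 3 [2,4-bis(benzyloxy)-6-bromophenyl]methanol
Conditions: NaBH4, THF/MeOH, 0 °C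
Reagents that add atoms: none
Why: Borohydride reduction of the aryl aldehyde to the benzylic alcohol leaves the aryl bromide and benzyl ethers untouched.

Step 3
Reactants: 3 [2,4-bis(benzyloxy)-6-bromophenyl]methanol
Product: 4 1,5-bis(benzyloxy)-3-bromo-2-(bromomethyl)benzene
Conditions: CBr4, PPh3, CH2Cl2, 0 °C; used crude
Reagents that add atoms: tetrabromomethane, BrC(Br)(Br)Br
Why: Appel bromination is neutral, so the electron-rich benzylic position is not ionised by acid; the labile bromide is used at once.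

Step 4
Reactants: 5 1-[4-(benzyloxy)phenyl]ethan-1-one, 4 1,5-bis(benzyloxy)-3-bromo-2-(bromomethyl)benzene
Product: 7 5,7-bis(benzyloxy)-2-[4-(benzyloxy)phenyl]-4H-chromene, via bromo ketone 6 (not isolated)
Conditions: 5 (1.3 equiv), LiN(SiMe3)2, THF, −78 °C; 4, −78 → 0 °C; then CuI (10 mol%), 1,10-phenanthroline, Cs2CO3, DMF, 100 °C
Reagents that add atoms: none
Why: The lithium enolate of 5 is C-benzylated by the benzylic bromide of 4 (SN2, C3–C4) while the aryl C–Br is inert at −78 °C; ketone 6 is then re-enolised by Cs2CO3 and the (Z)-enolate oxygen is arylated at C8a by copper catalysis (oxidative addition of the aryl bromide to the cuprous enolate, then C–O reductive elimination), which closes O1–C8a. The closest known reaction type is the copper-catalysed domino C-benzylation/intramolecular Ullmann O-arylation of 2-bromobenzyl bromides with enolisable carbonyl compounds to 4H-chromenes, together with enolate O-arylation routes to benzofurans. Ring C closes as a six-membered ring by intramolecular enolate O-arylation; the competing C-arylation would need a four-membered ring and is excluded. No stereocentre is formed: C2 and C3 leave the step as the enol ether, and steps 5 to 8 set them. The step needs mono-C-alkylation, which excess enolate, low temperature and a soft benzylic electrophile should secure, and discrimination between the two C–Br bonds, which the sp3/sp2 difference secures. Base-induced migration of the double bond to the 2H-chromene would be harmless, because hydroboration of either isomer puts oxygen on C3.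

Step 5
Reactants: 7 5,7-bis(benzyloxy)-2-[4-(benzyloxy)phenyl]-4H-chromene
Product: 8 rac-(2R,3S)-5,7-bis(benzyloxy)-2-[4-(benzyloxy)phenyl]chroman-3-ol (2,3-trans)
Conditions: BH3·THF, THF, 0 °C → rt; NaOH, H2O2
Reagents that add atoms: hydrogen peroxide, OO
Why: Hydroboration–oxidation of the cyclic enol ether puts boron on C3 (β to O1) with syn addition, so the 3-OH is trans to the 2-aryl group; the racemic outcome does not matter because both centres are reset in steps 6 to 8.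

Step 6
Reactants: 8 rac-(2R,3S)-5,7-bis(benzyloxy)-2-[4-(benzyloxy)phenyl]chroman-3-ol
Product: 9 rac-5,7-bis(benzyloxy)-2-[4-(benzyloxy)phenyl]chroman-3-one
Conditions: Dess–Martin periodinane, CH2Cl2, rt
Reagents that add atoms: none
Why: Dess–Martin oxidation under near-neutral conditions should give the flavan-3-one as it does for benzylated catechin; C3 becomes trigonal and C2 stays racemic.

Step 7
Reactants: 9 rac-5,7-bis(benzyloxy)-2-[4-(benzyloxy)phenyl]chroman-3-one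
Product: 10 (2S,3S)-5,7-bis(benzyloxy)-2-[4-(benzyloxy)phenyl]chroman-3-ol (2,3-cis)
Conditions: H2 (10 atm), RuCl2(xylbinap)(daipen) (1 mol%; matched ligand pair, of the handedness that delivers 2S,3S), t-BuOK (cat.), i-PrOH/THF, rt
Reagents that add atoms: none
Why: Noyori-type hydrogenation with dynamic kinetic resolution: t-BuOK racemises the acidic C2–H (benzylic, α to the ketone and to O1) faster than reduction and hydride is delivered anti to the 2-aryl group, so the cis alcohol is expected by analogy with α-aryl and α-aryloxy cyclic ketones; the catalyst enantiomer that gives the (2S,3S) product is chosen by trial and is to be confirmed by correlation.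

Step 8
Reactants: 9 rac-5,7-bis(benzyloxy)-2-[4-(benzyloxy)phenyl]chroman-3-one
Product: 11 (2R,3R)-5,7-bis(benzyloxy)-2-[4-(benzyloxy)phenyl]chroman-3-ol (2,3-cis)
Conditions: H2 (10 atm), RuCl2(xylbinap)(daipen) (1 mol%; matched ligand pair, of the handedness that delivers 2R,3R), t-BuOK (cat.), i-PrOH/THF, rt
Reagents that add atoms: none
Why: The same dynamic kinetic hydrogenation with the mirror-image catalyst should give the enantiomeric cis alcohol.

Step 9
Reactants: 10 (2S,3S)-5,7-bis(benzyloxy)-2-[4-(benzyloxy)phenyl]chroman-3-ol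
Product: 12 (2S,3S)-5,7-bis(benzyloxy)-2-[4-(benzyloxy)phenyl]-3-(TBS-oxy)chromane
Conditions: TBSCl, imidazole, DMF, rt → 40 °C
Reagents that add atoms: tert-butyldimethylsilyl chloride, CC(C)(C)[Si](C)(C)Cl
Why: Silyl ether formation on the axial 3-OH, as for benzylated epicatechin; the bulky axial OTBS later shields one face of C4.

Step 10
Reactants: 11 (2R,3R)-5,7-bis(benzyloxy)-2-[4-(benzyloxy)phenyl]chroman-3-ol
Product: 13 (2R,3R)-5,7-bis(benzyloxy)-2-[4-(benzyloxy)phenyl]-3-(TBS-oxy)chromane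
Conditions: TBSCl, imidazole, DMF, rt → 40 °C
Reagents that add atoms: tert-butyldimethylsilyl chloride, CC(C)(C)[Si](C)(C)Cl
Why: Same silyl ether formation in the enantiomeric series.

Step 11
Reactants: 12 (2S,3S)-5,7-bis(benzyloxy)-2-[4-(benzyloxy)phenyl]-3-(TBS-oxy)chromane
Product: 14 (2S,3S,4R)-5,7-bis(benzyloxy)-2-[4-(benzyloxy)phenyl]-3-(TBS-oxy)chroman-4-ol
Conditions: DDQ, CH2Cl2/H2O, rt
Reagents that add atoms: water, O
Why: DDQ abstracts hydride from C4 (benzylic to the 5,7-dioxygenated ring A) and water should trap the cation anti to the axial 3-OTBS, as known for benzylated epicatechin; this C4 configuration is erased in step 12.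

Step 12
Reactants: 14 (2S,3S,4R)-5,7-bis(benzyloxy)-2-[4-(benzyloxy)phenyl]-3-(TBS-oxy)chroman-4-ol
Product: 15 (2S,3R)-5,7-bis(benzyloxy)-2-[4-(benzyloxy)phenyl]-3-(TBS-oxy)chroman-4-one
Conditions: (n-Pr4N)RuO4 (5 mol%), NMO, 4 Å MS, CH2Cl2, rt
Reagents that add atoms: none
Why: Ley–Griffith oxidation of the benzylic alcohol is neutral, so the epimerisable C3 of the α-silyloxy ketone should keep its cis configuration.

Step 13
Reactants: 13 (2R,3R)-5,7-bis(benzyloxy)-2-[4-(benzyloxy)phenyl]-3-(TBS-oxy)chromane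
Product: 16 (2R,3R)-5,7-bis(benzyloxy)-2-[4-(benzyloxy)phenyl]-8-bromo-3-(TBS-oxy)chromane
Conditions: NBS, CH2Cl2, −78 → 0 °C
Reagents that add atoms: N-bromosuccinimide, O=C1CCC(=O)N1Br
Why: Electrophilic aromatic bromination should go to C8, which is less hindered than C6 between two benzyloxy groups, as for protected epicatechin.

Step 14
Reactants: 12 (2S,3S)-5,7-bis(benzyloxy)-2-[4-(benzyloxy)phenyl]-3-(TBS-oxy)chromane
Product: 17 (2S,3S)-5,7-bis(benzyloxy)-2-[4-(benzyloxy)phenyl]-8-bromo-3-(TBS-oxy)chromane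
Conditions: NBS, CH2Cl2, −78 → 0 °C
Reagents that add atoms: N-bromosuccinimide, O=C1CCC(=O)N1Br
Why: Same C8-selective electrophilic bromination in the enantiomeric series.

Step 15
Reactants: 16 (2R,3R)-8-bromo monomer, 15 (2S,3R)-4-ketone
Product: 19 U–M carbinol in which C4 of U carries a 4β-OH and, 4α, C8 of M (U: 2β-aryl, 3β-OTBS; M: 2α-aryl, 3α-OTBS, CH2 at C4; six benzyl ethers), via aryllithium 18 (not isolated)
Conditions: 16, t-BuLi (2 equiv), THF, −78 °C; then 15, −78 → −40 °C; H2O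
Reagents that add atoms: none
Why: Bromine–lithium exchange gives the C8 aryllithium, which should add to the 4-ketone from the face anti to the axial 3-OTBS (1,2-addition, as in the known synthesis of epicatechin-(4α→8)-epicatechin); this carbinol centre is reset in step 16.

Step 16
Reactants: 19 U–M carbinol
Product: 20 hexa-O-benzyl-bis-O-TBS-[ent-epiafzelechin-(4β→8)-epiafzelechin] (U: 2β-aryl, 3β-OTBS, 4β-link, all cis; M: 2α-aryl, 3α-OTBS, CH2 at C4)
Conditions: Bu3SnH, CF3CO2H, CH2Cl2, 0 °C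
Reagents that add atoms: none
Why: Ionic hydrogenation: acid ionises the doubly benzylic tertiary alcohol and Bu3SnH should deliver hydride anti to the axial 3β-OTBS, which leaves the 4-aryl group cis to it (4β).

Step 17
Reactants: 20 U–M dimer
Product: 21 U–M dimer with a 4β-OH on C4 of M (trans to its 3α-OTBS)
Conditions: DDQ, CH2Cl2/H2O, rt
Reagents that add atoms: water, O
Why: DDQ benzylic oxidation should occur at the only CH2 that is benzylic to a phloroglucinol ring (C4 of M), as in the preparation of dimeric procyanidin electrophiles; this C4 configuration is erased in step 18.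

Step 18
Reactants: 21 U–M dimer 4-ol
Product: 22 U–M dimer with a ketone at C4 of M
Conditions: (n-Pr4N)RuO4 (5 mol%), NMO, 4 Å MS, CH2Cl2, rt
Reagents that add atoms: none
Why: Ley–Griffith oxidation of the benzylic alcohol under neutral conditions, as in step 12.

Step 19
Reactants: 17 (2S,3S)-8-bromo monomer, 22 U–M dimer ketone
Product: 24 U–M–L carbinol in which C4 of M carries a 4α-OH and, 4β, C8 of L (L: 2β-aryl, 3β-OTBS, CH2 at C4; nine benzyl ethers, three OTBS), via aryllithium 23 (not isolated)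
Conditions: 17, t-BuLi (2 equiv), THF, −78 °C; then 22, −78 → −40 °C; H2O
Reagents that add atoms: none
Why: Same bromine–lithium exchange and 1,2-addition as in step 15; the aryllithium should attack the ketone of M anti to its axial 3α-OTBS, forming C4(M)–C8(L).

Step 20
Reactants: 24 U–M–L carbinol
Product: 25 nona-O-benzyl-tris-O-TBS-[ent-epiafzelechin-(4β→8)-epiafzelechin-(4α→8)-ent-epiafzelechin] (M now 2α-aryl, 3α-OTBS, 4α-link, all cis)
Conditions: Bu3SnH, CF3CO2H, CH2Cl2, 0 °C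
Reagents that add atoms: none
Why: Ionic hydrogenation as in step 16; hydride should add anti to the 3α-OTBS of M, which puts the L aryl group 4α.

Step 21
Reactants: 25 protected trimer
Product: 26 protected trimer with a 4α-OH on C4 of L (L: 2S,3S,4R; 3,4-trans)
Conditions: DDQ, CH2Cl2/H2O, 0 °C → rt
Reagents that add atoms: water, O
Why: DDQ hydride abstraction at the last benzylic CH2 (C4 of L) and capture of the cation by water anti to the axial 3β-OTBS should set the 4α-hydroxyl, the stereochemical course known for 2,3-cis flavan-3-ol ethers.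

Step 22
Reactants: 26 protected trimer 4-ol
Product: 27 nona-O-benzyl trimer with free 3-OH on U, M and L and free 4-OH on L
Conditions: Bu4NF, THF, rt
Reagents that add atoms: none
Why: Fluoride cleaves the three secondary silyl ethers; benzyl ethers and the benzylic alcohol are stable to it.

Step 23
Reactants: 27 nona-O-benzyl trimer
Product: 28 target, (2S,3S,4R)-8-{(2R,3R,4S)-8-[(2S,3S,4R)-3,5,7-trihydroxy-2-(4-hydroxyphenyl)chroman-4-yl]-3,5,7-trihydroxy-2-(4-hydroxyphenyl)chroman-4-yl}-2-(4-hydroxyphenyl)chromane-3,4,5,7-tetrol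
Conditions: H2 (1 atm), Pd(OH)2/C, THF/MeOH, rt; stopped at complete debenzylation
Reagents that add atoms: none
Why: Hydrogenolysis of the nine aryl benzyl ethers under neutral conditions should be faster than cleavage of the benzylic 4-hydroxyl of L, which needs acid to ionise.

**Compound list**

1 | 1,3-bis(benzyloxy)-5-bromobenzene | Brc1cc(OCc2ccccc2)cc(OCc2ccccc2)c1 | starting material
2 | 2,4-bis(benzyloxy)-6-bromobenzaldehyde | O=Cc1c(Br)cc(OCc2ccccc2)cc1OCc1ccccc1 | intermediate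
3 | [2,4-bis(benzyloxy)-6-bromophenyl]methanol | OCc1c(Br)cc(OCc2ccccc2)cc1OCc1ccccc1 | intermediate
4 | 1,5-bis(benzyloxy)-3-bromo-2-(bromomethyl)benzene | BrCc1c(Br)cc(OCc2ccccc2)cc1OCc1ccccc1 | intermediate
5 | 1-[4-(benzyloxy)phenyl]ethan-1-one | CC(=O)c1ccc(OCc2ccccc2)cc1 | starting material
6 | 3-[2,4-bis(benzyloxy)-6-bromophenyl]-1-[4-(benzyloxy)phenyl]propan-1-one | O=C(CCc1c(Br)cc(OCc2ccccc2)cc1OCc1ccccc1)c1ccc(OCc2ccccc2)cc1 | intermediate
7 | 5,7-bis(benzyloxy)-2-[4-(benzyloxy)phenyl]-4H-chromene | C1(c2ccc(OCc3ccccc3)cc2)=CCc2c(OCc3ccccc3)cc(OCc3ccccc3)cc2O1 | intermediate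
8 | rac-(2R,3S)-5,7-bis(benzyloxy)-2-[4-(benzyloxy)phenyl]chroman-3-ol (both enantiomers shown) | O[C@H]1Cc2c(OCc3ccccc3)cc(OCc3ccccc3)cc2O[C@@H]1c1ccc(OCc2ccccc2)cc1.O[C@@H]1Cc2c(OCc3ccccc3)cc(OCc3ccccc3)cc2O[C@H]1c1ccc(OCc2ccccc2)cc1 | intermediate
9 | rac-5,7-bis(benzyloxy)-2-[4-(benzyloxy)phenyl]chroman-3-one | O=C1Cc2c(OCc3ccccc3)cc(OCc3ccccc3)cc2OC1c1ccc(OCc2ccccc2)cc1 | intermediate
10 | (2S,3S)-5,7-bis(benzyloxy)-2-[4-(benzyloxy)phenyl]chroman-3-ol | O[C@H]1Cc2c(OCc3ccccc3)cc(OCc3ccccc3)cc2O[C@H]1c1ccc(OCc2ccccc2)cc1 | intermediate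
11 | (2R,3R)-5,7-bis(benzyloxy)-2-[4-(benzyloxy)phenyl]chroman-3-ol | O[C@@H]1Cc2c(OCc3ccccc3)cc(OCc3ccccc3)cc2O[C@@H]1c1ccc(OCc2ccccc2)cc1 | intermediate
12 | (2S,3S)-5,7-bis(benzyloxy)-2-[4-(benzyloxy)phenyl]-3-(TBS-oxy)chromane | CC(C)(C)[Si](C)(C)O[C@H]1Cc2c(OCc3ccccc3)cc(OCc3ccccc3)cc2O[C@H]1c1ccc(OCc2ccccc2)cc1 | intermediate
13 | (2R,3R)-5,7-bis(benzyloxy)-2-[4-(benzyloxy)phenyl]-3-(TBS-oxy)chromane | CC(C)(C)[Si](C)(C)O[C@@H]1Cc2c(OCc3ccccc3)cc(OCc3ccccc3)cc2O[C@@H]1c1ccc(OCc2ccccc2)cc1 | intermediate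
14 | (2S,3S,4R)-5,7-bis(benzyloxy)-2-[4-(benzyloxy)phenyl]-3-(TBS-oxy)chroman-4-ol | CC(C)(C)[Si](C)(C)O[C@H]1[C@H](O)c2c(OCc3ccccc3)cc(OCc3ccccc3)cc2O[C@H]1c1ccc(OCc2ccccc2)cc1 | intermediate
15 | (2S,3R)-5,7-bis(benzyloxy)-2-[4-(benzyloxy)phenyl]-3-(TBS-oxy)chroman-4-one | CC(C)(C)[Si](C)(C)O[C@H]1C(=O)c2c(OCc3ccccc3)cc(OCc3ccccc3)cc2O[C@H]1c1ccc(OCc2ccccc2)cc1 | intermediate
16 | (2R,3R)-5,7-bis(benzyloxy)-2-[4-(benzyloxy)phenyl]-8-bromo-3-(TBS-oxy)chromane | CC(C)(C)[Si](C)(C)O[C@@H]1Cc2c(OCc3ccccc3)cc(OCc3ccccc3)c(Br)c2O[C@@H]1c1ccc(OCc2ccccc2)cc1 | intermediate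
17 | (2S,3S)-5,7-bis(benzyloxy)-2-[4-(benzyloxy)phenyl]-8-bromo-3-(TBS-oxy)chromane | CC(C)(C)[Si](C)(C)O[C@H]1Cc2c(OCc3ccccc3)cc(OCc3ccccc3)c(Br)c2O[C@H]1c1ccc(OCc2ccccc2)cc1 | intermediate
18 | 8-lithio derivative of 13 | CC(C)(C)[Si](C)(C)O[C@@H]1Cc2c(OCc3ccccc3)cc(OCc3ccccc3)c([Li])c2O[C@@H]1c1ccc(OCc2ccccc2)cc1 | intermediate
19 | U–M carbinol (C4 of U: 4β-OH, 4α-aryl) | c9ccccc9COc1ccc([C@H]2Oc3c(c(OCc9ccccc9)cc(OCc9ccccc9)c3[C@]3(O)c4c(OCc9ccccc9)cc(OCc9ccccc9)cc4O[C@@H](c4ccc(OCc9ccccc9)cc4)[C@H]3O[Si](C)(C)C(C)(C)C)C[C@H]2O[Si](C)(C)C(C)(C)C)cc1 | intermediate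
20 | hexa-O-benzyl-bis-O-TBS-[ent-epiafzelechin-(4β→8)-epiafzelechin] | c9ccccc9COc1ccc([C@H]2Oc3c(c(OCc9ccccc9)cc(OCc9ccccc9)c3[C@H]3c4c(OCc9ccccc9)cc(OCc9ccccc9)cc4O[C@@H](c4ccc(OCc9ccccc9)cc4)[C@H]3O[Si](C)(C)C(C)(C)C)C[C@H]2O[Si](C)(C)C(C)(C)C)cc1 | intermediate
21 | dimer 20 with 4β-OH on C4 of M | c9ccccc9COc1ccc([C@H]2Oc3c(c(OCc9ccccc9)cc(OCc9ccccc9)c3[C@H]3c4c(OCc9ccccc9)cc(OCc9ccccc9)cc4O[C@@H](c4ccc(OCc9ccccc9)cc4)[C@H]3O[Si](C)(C)C(C)(C)C)[C@H](O)[C@H]2O[Si](C)(C)C(C)(C)C)cc1 | intermediate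
22 | dimer 20 with C4 of M as ketone | c9ccccc9COc1ccc([C@H]2Oc3c(c(OCc9ccccc9)cc(OCc9ccccc9)c3[C@H]3c4c(OCc9ccccc9)cc(OCc9ccccc9)cc4O[C@@H](c4ccc(OCc9ccccc9)cc4)[C@H]3O[Si](C)(C)C(C)(C)C)C(=O)[C@H]2O[Si](C)(C)C(C)(C)C)cc1 | intermediate
23 | 8-lithio derivative of 12 | CC(C)(C)[Si](C)(C)O[C@H]1Cc2c(OCc3ccccc3)cc(OCc3ccccc3)c([Li])c2O[C@H]1c1ccc(OCc2ccccc2)cc1 | intermediate
24 | U–M–L carbinol (C4 of M: 4α-OH, 4β-aryl) | c9ccccc9COc1ccc([C@H]2Oc3c(c(OCc9ccccc9)cc(OCc9ccccc9)c3[C@H]3c4c(OCc9ccccc9)cc(OCc9ccccc9)cc4O[C@@H](c4ccc(OCc9ccccc9)cc4)[C@H]3O[Si](C)(C)C(C)(C)C)[C@@](c3c(OCc9ccccc9)cc(OCc9ccccc9)c4c3O[C@@H](c3ccc(OCc9ccccc9)cc3)[C@@H](O[Si](C)(C)C(C)(C)C)C4)(O)[C@H]2O[Si](C)(C)C(C)(C)C)cc1 | intermediate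
25 | nona-O-benzyl-tris-O-TBS-[ent-epiafzelechin-(4β→8)-epiafzelechin-(4α→8)-ent-epiafzelechin] | c9ccccc9COc1ccc([C@H]2Oc3c(c(OCc9ccccc9)cc(OCc9ccccc9)c3[C@H]3c4c(OCc9ccccc9)cc(OCc9ccccc9)cc4O[C@@H](c4ccc(OCc9ccccc9)cc4)[C@H]3O[Si](C)(C)C(C)(C)C)[C@@H](c3c(OCc9ccccc9)cc(OCc9ccccc9)c4c3O[C@@H](c3ccc(OCc9ccccc9)cc3)[C@@H](O[Si](C)(C)C(C)(C)C)C4)[C@H]2O[Si](C)(C)C(C)(C)C)cc1 | intermediate
26 | trimer 25 with 4α-OH on C4 of L | c9ccccc9COc1ccc([C@H]2Oc3c(c(OCc9ccccc9)cc(OCc9ccccc9)c3[C@H]3c4c(OCc9ccccc9)cc(OCc9ccccc9)cc4O[C@@H](c4ccc(OCc9ccccc9)cc4)[C@H]3O[Si](C)(C)C(C)(C)C)[C@@H](c3c(OCc9ccccc9)cc(OCc9ccccc9)c4c3O[C@@H](c3ccc(OCc9ccccc9)cc3)[C@@H](O[Si](C)(C)C(C)(C)C)[C@@H]4O)[C@H]2O[Si](C)(C)C(C)(C)C)cc1 | intermediate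
27 | nona-O-benzyl trimer, 3-OH (U, M, L) and 4-OH (L) free | c9ccccc9COc1ccc([C@H]2Oc3c(c(OCc9ccccc9)cc(OCc9ccccc9)c3[C@H]3c4c(OCc9ccccc9)cc(OCc9ccccc9)cc4O[C@@H](c4ccc(OCc9ccccc9)cc4)[C@H]3O)[C@@H](c3c(OCc9ccccc9)cc(OCc9ccccc9)c4c3O[C@@H](c3ccc(OCc9ccccc9)cc3)[C@@H](O)[C@@H]4O)[C@H]2O)cc1 | intermediate
28 | target (CNP0159291.1) | Oc1ccc([C@H]2Oc3c(c(O)cc(O)c3[C@H]3c4c(O)cc(O)cc4O[C@@H](c4ccc(O)cc4)[C@H]3O)[C@@H](c3c(O)cc(O)c4c3O[C@@H](c3ccc(O)cc3)[C@@H](O)[C@@H]4O)[C@H]2O)cc1 | target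

**Count**

Total steps: 23. Longest linear sequence: 19 steps (1–7, 9, 11, 12, 15–23).

**Steps most likely to fail**

Step 4. The second stage may stall, because the ketone enolate of 6 is only weakly acidic and its copper-mediated O-arylation can be slow, with aldol self-condensation competing. The fallback sets out from 6, isolated after the alkylation stage. Palladium-catalysed hydroxylation of the aryl bromide (Pd2(dba)3, t-BuXPhos, KOH, dioxane/H2O) would give 3-[2,4-bis(benzyloxy)-6-hydroxyphenyl]-1-[4-(benzyloxy)phenyl]propan-1-one F1. Acid-catalysed cyclodehydration through the cyclic hemiketal (p-TsOH, toluene, reflux) then gives 7, where the route is rejoined. Here O1 comes from hydroxide and ring C closes at C2 instead of C8a.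

Step 7 (and its mirror, step 8). Racemisation at C2 may be too slow relative to reduction, or facial discrimination poor, so that the dynamic kinetic resolution is incomplete. The fallback sets out from 9. Reduction with LiBH(s-Bu)3 (THF, −78 °C), known to give 2,3-cis alcohols from benzylated flavan-3-ones, would give the racemic cis alcohol F2. Esterification with (S)-O-methylmandelic acid (DCC, DMAP) gives the diastereomeric esters F3 and F4, separated by chromatography or crystallisation. Methanolysis (K2CO3, MeOH) returns 10 from F3 and 11 from F4.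

Step 23. The benzylic 4-hydroxyl of L may be lost by hydrogenolysis before debenzylation is complete. The fallback sets out from 26. Oxidation of the 4-hydroxyl ((n-Pr4N)RuO4, NMO) gives the protected trimer 4-ketone F5. Desilylation under buffered acidic conditions (HF·pyridine, THF, to avoid base epimerisation at C3) gives the triol ketone F6. Hydrogenolysis (H2, Pd(OH)2/C), now with no benzylic C–O bond present, gives the free phenolic 4-ketone F7. Hydroxyl-directed reduction with Me4NBH(OAc)3 (MeCN/AcOH, −30 °C), in which the 3β-hydroxyl delivers hydride to the same face of C4, should then give the 3,4-trans diol 28.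

**Further compounds**

F1 | step 4 | 3-[2,4-bis(benzyloxy)-6-hydroxyphenyl]-1-[4-(benzyloxy)phenyl]propan-1-one | O=C(CCc1c(O)cc(OCc2ccccc2)cc1OCc1ccccc1)c1ccc(OCc2ccccc2)cc1
F2 | step 7 | rac-cis-5,7-bis(benzyloxy)-2-[4-(benzyloxy)phenyl]chroman-3-ol (both enantiomers shown) | O[C@H]1Cc2c(OCc3ccccc3)cc(OCc3ccccc3)cc2O[C@H]1c1ccc(OCc2ccccc2)cc1.O[C@@H]1Cc2c(OCc3ccccc3)cc(OCc3ccccc3)cc2O[C@@H]1c1ccc(OCc2ccccc2)cc1
F3 | step 7 | (S)-O-methylmandelate of 10 | CO[C@H](C(=O)O[C@H]1Cc2c(OCc3ccccc3)cc(OCc3ccccc3)cc2O[C@H]1c1ccc(OCc2ccccc2)cc1)c1ccccc1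
F4 | step 7 | (S)-O-methylmandelate of 11 | CO[C@H](C(=O)O[C@@H]1Cc2c(OCc3ccccc3)cc(OCc3ccccc3)cc2O[C@@H]1c1ccc(OCc2ccccc2)cc1)c1ccccc1
F5 | step 23 | protected trimer with C4 of L as ketone | c9ccccc9COc1ccc([C@H]2Oc3c(c(OCc9ccccc9)cc(OCc9ccccc9)c3[C@H]3c4c(OCc9ccccc9)cc(OCc9ccccc9)cc4O[C@@H](c4ccc(OCc9ccccc9)cc4)[C@H]3O[Si](C)(C)C(C)(C)C)[C@@H](c3c(OCc9ccccc9)cc(OCc9ccccc9)c4c3O[C@@H](c3ccc(OCc9ccccc9)cc3)[C@@H](O[Si](C)(C)C(C)(C)C)C4=O)[C@H]2O[Si](C)(C)C(C)(C)C)cc1
F6 | step 23 | nona-O-benzyl trimer 4-ketone with free 3-OH groups | c9ccccc9COc1ccc([C@H]2Oc3c(c(OCc9ccccc9)cc(OCc9ccccc9)c3[C@H]3c4c(OCc9ccccc9)cc(OCc9ccccc9)cc4O[C@@H](c4ccc(OCc9ccccc9)cc4)[C@H]3O)[C@@H](c3c(OCc9ccccc9)cc(OCc9ccccc9)c4c3O[C@@H](c3ccc(OCc9ccccc9)cc3)[C@@H](O)C4=O)[C@H]2O)cc1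
F7 | step 23 | free phenolic trimer with C4 of L as ketone | Oc1ccc([C@H]2Oc3c(c(O)cc(O)c3[C@H]3c4c(O)cc(O)cc4O[C@@H](c4ccc(O)cc4)[C@H]3O)[C@@H](c3c(O)cc(O)c4c3O[C@@H](c3ccc(O)cc3)[C@@H](O)C4=O)[C@H]2O)cc1
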